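**Retrosynthetic overview**

1. Target 13 is the cyclic hemiketal of a (2R)-2',6'-dihydroxyflavanone. Flavanone numbering is used throughout: ring A = C4a/C5–C8/C8a, ring B = the dihydroxyphenyl ring, ring C = pyranone, ring D = dimethylpyran (O7, C2'', C3'', C4''), ring E = the hemiketal 1,3-dioxane. Opening ring E (C4–O2') gives free flavanone 12.
2. Key disconnection: ring D is cut at C6–C4'' and at O7–C2'', which gives prenal and a 7-phenol. The same operation is traced back through ring C (O1–C2), so the precursor is the open chalcone 6.
3. Enabling feature: C6 is the only unsubstituted carbon of ring A. It lies between the free O7–H and C5–OMe, C8 is blocked by the prenyl group, and ring B is silenced as its bis-MOM ether. The phenol/enal annulation can therefore close only across C6/O7 (linear pyran).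
4. Chalcone 6 comes from a Claisen–Schmidt union of C-prenylated acetophenone 5 and aldehyde 2. C2 is formed racemic and resolved by asymmetric transfer hydrogenation (kinetic resolution).
5. Ring order: A and B are purchased; D and then C form in the key step; E forms last, on MOM removal.

Key step: step 4

Assumption: the bridged hemiketal is taken as the resting form of free flavanone 12 (no 5-OH holds C4 as a ketone). The bicyclo[3.3.1] bridge ties the configuration of C4 to that of C2, so only C2 (R in flavanone numbering) has to be set.

**Route**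

Step 1
Reactants: 1 2,6-dihydroxybenzaldehyde
Product: 2 2,6-bis(methoxymethoxy)benzaldehyde
Conditions: NaH, MOMCl, DMF, 0 °C to rt
Reagents that add atoms: chloromethyl methyl ether (MOMCl), COCCl
Why: Williamson-type O-alkylation of the doubly deprotonated bis-phenol (NaH is used so that the chelated OH also reacts) should give the bis-MOM ether, which tolerates hydroxide, amine salts and formate reduction and comes off with dilute acid; no stereocenter is formed.

Step 2
Reactants: 3 1-(2,4-dihydroxy-6-methoxyphenyl)ethan-1-one, 4 1-bromo-3-methylbut-2-ene (prenyl bromide)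
Product: 5 1-[2,4-dihydroxy-6-methoxy-3-(3-methylbut-2-en-1-yl)phenyl]ethan-1-one
Conditions: 10% aq KOH, 0 °C to rt
Reagents that add atoms: none
Why: C-prenylation of the ambident phenoxide in water (hydrogen bonding to oxygen favours attack through carbon) should occur mainly at C3, the carbon flanked by both phenoxide oxygens, with the C5 isomer and O-prenyl ethers as minor products removed by chromatography, so a modest yield is expected; no stereocenter is formed.

Step 3
Reactants: 5 1-[2,4-dihydroxy-6-methoxy-3-(3-methylbut-2-en-1-yl)phenyl]ethan-1-one, 2 2,6-bis(methoxymethoxy)benzaldehyde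
Product: 6 (E)-3-[2,6-bis(methoxymethoxy)phenyl]-1-[2,4-dihydroxy-6-methoxy-3-(3-methylbut-2-en-1-yl)phenyl]prop-2-en-1-one
Conditions: 50% aq KOH, EtOH, rt
Reagents that add atoms: none
Why: Claisen–Schmidt condensation (crossed aldol addition of the methyl ketone enolate to the non-enolizable aldehyde, then E1cB dehydration) should give the E-enone under thermodynamic control, the MOM ethers being stable to hydroxide; no stereocenter is formed.

Step 4
Reactants: 6 (E)-3-[2,6-bis(methoxymethoxy)phenyl]-1-[2,4-dihydroxy-6-methoxy-3-(3-methylbut-2-en-1-yl)phenyl]prop-2-en-1-one, 7 3-methylbut-2-enal (prenal)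
Product: 10 racemic 2-[2,6-bis(methoxymethoxy)phenyl]-5-methoxy-8,8-dimethyl-10-(3-methylbut-2-en-1-yl)-2,3-dihydropyrano[3,2-g]chromen-4-one, via ortho-quinone methide 8 (not isolated), via pyranochalcone 9 (not isolated)
Conditions: ethylenediammonium diacetate (cat.), toluene, 110 °C; then NaOAc, EtOH, 80 °C, same flask
Reagents that add atoms: none
Why: Ethylenediammonium diacetate turns prenal into an iminium ion that is attacked by the future C6 of ring A (Knoevenagel-type C-alkylation ortho to the free O7–H); loss of the amine gives ortho-quinone methide 8, whose oxa-6π electrocyclization makes the O7–C2'' bond, so C6–C4'' and O7–C2'' both form here before acetate mediates conjugate addition of the chelated O1–H to the enone. The closest known reaction type is the amine-salt-catalysed phenol/enal formal (3+3) chromene annulation of acylphloroglucinols, run in tandem with the base-mediated chalcone–flavanone isomerization. Ring D closes by thermal disrotatory 6π electrocyclization of the 1-oxatriene, ring C by 6-endo-trig oxa-Michael addition. The new stereocenter C2 forms without a controlling element, so 10 is racemic and is resolved in step 5. The step needs regioselectivity for C6/O7 and chemoselectivity for ring A: the first is secured because C6 is the only CH of ring A, C8 is blocked by the prenyl group and the only hydroxyl next to C6 is O7–H (O5 is methylated); the second because ring B, as its bis-MOM ether, has no free hydroxyl. Closure of ring C should be driven by relief of the twist that the aroyl group, flanked by O1–H and C5–OMe, imposes on the open enone.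

Step 5
Reactants: 10 racemic 2-[2,6-bis(methoxymethoxy)phenyl]-5-methoxy-8,8-dimethyl-10-(3-methylbut-2-en-1-yl)-2,3-dihydropyrano[3,2-g]chromen-4-one
Product: 11 (2R)-2-[2,6-bis(methoxymethoxy)phenyl]-5-methoxy-8,8-dimethyl-10-(3-methylbut-2-en-1-yl)-2,3-dihydropyrano[3,2-g]chromen-4-one
Conditions: RuCl(p-cymene)[(S,S)-TsDPEN] (cat.), HCO2H/Et3N (5:2), EtOAc, rt to 40 °C, stopped just past half conversion
Reagents that add atoms: none
Why: Kinetic resolution by Noyori–Ikariya asymmetric transfer hydrogenation: the (S,S)-catalyst delivers hydride to the Re face of C4, which in the (2S)-enantiomer is the axial face anti to the 2-aryl group, so the (2S)-ketone should be reduced to the cis-(2S,4S)-flavan-4-ol while (2R)-11 is left and separated by chromatography, its enantiopurity being raised by running slightly past half conversion; the acidic formate medium does not open ring C, so C2 is not scrambled.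

Step 6
Reactants: 11 (2R)-2-[2,6-bis(methoxymethoxy)phenyl]-5-methoxy-8,8-dimethyl-10-(3-methylbut-2-en-1-yl)-2,3-dihydropyrano[3,2-g]chromen-4-one
Product: 13 CNP0170313.2 (bridged hemiketal), via free flavanone 12 (not isolated)
Conditions: 3 M aq HCl, THF, 40 °C
Reagents that add atoms: none
Why: Acid hydrolysis of the two MOM acetals frees both ring B phenols, and one of them (the two are equivalent by rotation about C2–C1') adds to the C4 ketone (6-exo-trig hemiketalization) to close ring E; the bicyclo[3.3.1] bridge admits only one configuration at C4 for a given C2, so the hemiketal stereocenter is set by C2 under thermodynamic control and the aqueous medium avoids a mixed methyl ketal.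

**Compound list**

1 | 2,6-dihydroxybenzaldehyde | O=Cc1c(O)cccc1O | starting material
2 | 2,6-bis(methoxymethoxy)benzaldehyde | O=Cc1c(OCOC)cccc1OCOC | intermediate
3 | 1-(2,4-dihydroxy-6-methoxyphenyl)ethan-1-one | CC(=O)c1c(O)cc(O)cc1OC | starting material
4 | 1-bromo-3-methylbut-2-ene (prenyl bromide) | CC(C)=CCBr | starting material
5 | 1-[2,4-dihydroxy-6-methoxy-3-(3-methylbut-2-en-1-yl)phenyl]ethan-1-one | CC(=O)c1c(O)c(CC=C(C)C)c(O)cc1OC | intermediate
6 | (E)-3-[2,6-bis(methoxymethoxy)phenyl]-1-[2,4-dihydroxy-6-methoxy-3-(3-methylbut-2-en-1-yl)phenyl]prop-2-en-1-one | COCOc1cccc(OCOC)c1/C=C/C(=O)c1c(O)c(CC=C(C)C)c(O)cc1OC | intermediate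
7 | 3-methylbut-2-enal (prenal) | CC(C)=CC=O | starting material
8 | ortho-quinone methide of 6 (future C7 as C=O, future C6 carrying the exocyclic 3-methylbut-2-en-1-ylidene group) | COCOc1cccc(OCOC)c1/C=C/C(=O)C1=C(OC)C(=CC=C(C)C)C(=O)C(CC=C(C)C)=C1O | intermediate (not isolated)
9 | (E)-3-[2,6-bis(methoxymethoxy)phenyl]-1-[7-hydroxy-5-methoxy-2,2-dimethyl-8-(3-methylbut-2-en-1-yl)-2H-chromen-6-yl]prop-2-en-1-one (pyranochalcone) | COCOc1cccc(OCOC)c1/C=C/C(=O)c1c(O)c(CC=C(C)C)c2OC(C)(C)C=Cc2c1OC | intermediate (not isolated)
10 | racemic 2-[2,6-bis(methoxymethoxy)phenyl]-5-methoxy-8,8-dimethyl-10-(3-methylbut-2-en-1-yl)-2,3-dihydropyrano[3,2-g]chromen-4-one | COCOc1cccc(OCOC)c1C1CC(=O)c2c(OC)c3C=CC(C)(C)Oc3c(CC=C(C)C)c2O1 | intermediate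
11 | (2R)-2-[2,6-bis(methoxymethoxy)phenyl]-5-methoxy-8,8-dimethyl-10-(3-methylbut-2-en-1-yl)-2,3-dihydropyrano[3,2-g]chromen-4-one | COCOc1cccc(OCOC)c1[C@H]1CC(=O)c2c(OC)c3C=CC(C)(C)Oc3c(CC=C(C)C)c2O1 | intermediate
12 | (2R)-2-(2,6-dihydroxyphenyl)-5-methoxy-8,8-dimethyl-10-(3-methylbut-2-en-1-yl)-2,3-dihydropyrano[3,2-g]chromen-4-one | Oc1cccc(O)c1[C@H]1CC(=O)c2c(OC)c3C=CC(C)(C)Oc3c(CC=C(C)C)c2O1 | intermediate (not isolated)
13 | CNP0170313.2: hemiketal of 12 in which C4 (R) carries OH and is bridged through O2' of ring B to C2 (R), 6'-OH free | COc1c2c(c(CC=C(C)C)c3c1[C@@]1(O)C[C@@H](O3)c3c(O)cccc3O1)OC(C)(C)C=C2 | target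

**Step count and risks**

Total step count: 6. Longest linear sequence: 5 steps (3 → 5 → 6 → 10 → 11 → 13).

Steps most likely to fail:

Step 5. The reduction may be too slow at the C4 ketone, which is hindered by C5–OMe and deactivated by three conjugated oxygens, or the catalyst may discriminate the two enantiomers poorly, so that enantiopure ketone is not recovered. Fallback, setting out from 10 and coming back at 11: reduction with NaBH4 (MeOH/THF, 0 °C) should give the racemic 2,4-cis-flavan-4-ol F1 by axial hydride attack. Enzymatic kinetic resolution by acylation (Burkholderia cepacia lipase, vinyl acetate, t-BuOMe, 35 °C) is expected, by the usual empirical model for secondary aryl carbinols, to acylate the (4R)-alcohol and give the (2R,4R)-acetate F2, which is separated from the unreacted (2S,4S)-alcohol. Methanolysis (K2CO3, MeOH, rt) gives the (2R,4R)-flavan-4-ol F3, and oxidation with Dess–Martin periodinane (NaHCO3, CH2Cl2) returns the ketone 11 without touching C2.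

Step 3. Enolization of the ketone may be incomplete because both phenols are ionized first, and addition to the hindered, electron-rich aldehyde may be slow, so that conversion stalls or retro-aldol and premature ring closure compete. Fallback, setting out from 5 and coming back at 10: the pyran annulation is moved ahead of the condensation. Acetophenone 5 and prenal (ethylenediammonium diacetate, toluene, 110 °C) should give the chromene ketone F4, which keeps only the chelated hydroxyl. Its Claisen–Schmidt condensation with 2 (KOH, EtOH, rt) then gives pyranochalcone 9, now isolated, and NaOAc in EtOH at 80 °C closes ring C to 10.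

Step 4. Carbon–carbon bond formation at C6 may stall, since C6 sits between OMe and OH on an acyl-conjugated ring, while prenal is lost to amine-mediated self-condensation, or ring C may close incompletely. Fallback, setting out from 6 and coming back at 10: alkylation of the only non-chelated hydroxyl (O7–H) with 3-chloro-3-methylbut-1-yne (K2CO3, KI, acetone, 60 °C) gives the aryl 1,1-dimethylpropargyl ether F5. Heating in N,N-diethylaniline at 180 °C should trigger the propargyl Claisen rearrangement to C6, a 1,5-hydrogen shift to the same ortho-quinone methide 8 and electrocyclization to 9, which NaOAc in EtOH at 80 °C converts into 10.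

Further compounds
F1 | step 5 | racemic 2,4-cis-2-[2,6-bis(methoxymethoxy)phenyl]-5-methoxy-8,8-dimethyl-10-(3-methylbut-2-en-1-yl)-3,4-dihydro-2H-pyrano[3,2-g]chromen-4-ol | COCOc1cccc(OCOC)c1C1CC(O)c2c(OC)c3C=CC(C)(C)Oc3c(CC=C(C)C)c2O1
F2 | step 5 | (2R,4R)-2-[2,6-bis(methoxymethoxy)phenyl]-5-methoxy-8,8-dimethyl-10-(3-methylbut-2-en-1-yl)-3,4-dihydro-2H-pyrano[3,2-g]chromen-4-yl acetate | COCOc1cccc(OCOC)c1[C@H]1C[C@@H](OC(C)=O)c2c(OC)c3C=CC(C)(C)Oc3c(CC=C(C)C)c2O1
F3 | step 5 | (2R,4R)-2-[2,6-bis(methoxymethoxy)phenyl]-5-methoxy-8,8-dimethyl-10-(3-methylbut-2-en-1-yl)-3,4-dihydro-2H-pyrano[3,2-g]chromen-4-ol | COCOc1cccc(OCOC)c1[C@H]1C[C@@H](O)c2c(OC)c3C=CC(C)(C)Oc3c(CC=C(C)C)c2O1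
F4 | step 3 | 1-[7-hydroxy-5-methoxy-2,2-dimethyl-8-(3-methylbut-2-en-1-yl)-2H-chromen-6-yl]ethan-1-one | CC(=O)c1c(O)c(CC=C(C)C)c2OC(C)(C)C=Cc2c1OC
F5 | step 4 | (E)-3-[2,6-bis(methoxymethoxy)phenyl]-1-[2-hydroxy-6-methoxy-3-(3-methylbut-2-en-1-yl)-4-(2-methylbut-3-yn-2-yloxy)phenyl]prop-2-en-1-one | COCOc1cccc(OCOC)c1/C=C/C(=O)c1c(O)c(CC=C(C)C)c(OC(C)(C)C#C)cc1OC
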